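In a one-step world every substrate that leaves becomes target, at a rate that grows with warmth, so the bench rule says: warm the flask, wait less, collect the same yield.

| flask | substrate | gas | temperature | remark | time |
|---|---|---|---|---|---|
| spring | 1.3 M | 200 mM (held) | 12 °C | run made earlier |  |
| winter | 2 M | 200 mM (held) | 40 °C | run made earlier |  |
| grey | 0.92 M | 200 mM (held) | 25 °C |  | 80 min |
| violet | 0.92 M | 200 mM (held) | 50 °C |  | 80 min |
| teal | 0.92 M | 200 mM (held) | 0 °C |  | 80 min |

| run | time / min | target / % | substrate / % |
|---|---|---|---|
| spring | 8.00 | 16 | 78 |
| spring | 25.0 | 32 | 35 |
| spring | 50.0 | 39 | 9 |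
| spring | 60.0 | 41 | 6 |
| spring | 90.0 | 43 | 2 |
| spring | 120 | 45 | 1 |
| spring | 150 | 45 | 2 |
| winter | 3.00 | 11 | 55 |
| winter | 5.00 | 15 | 30 |
| winter | 8.00 | 21 | 7 |
| winter | 12.0 | 19 | 2 |
| winter | 15.0 | 20 | 0 |
| winter | 25.0 | 22 | 0 |
| winter | 40.0 | 20 | 1 |

(standard deviation of a reading: 1.5 percentage points)

- at the start none of the gas is in solution

- the flask with the highest amount of target, in percent of the substrate charged ("all alike" if they lie within 1.5 percentage points) (grey / violet / teal / all alike)
- final target, as a percentage of the substrate charged, in grey
- final target, as a percentage of the substrate charged, in violet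
- final target, as a percentage of the substrate charged, in teal

Applied honestly, the rule reads a pseudo-first-order rate from the substrate column, 0.0543 min⁻¹ in the spring run and 0.485 min⁻¹ on the last stretch of the winter run. Spread evenly on a logarithmic scale of temperature, these readings give 0.150 min⁻¹ for grey, 1.06 min⁻¹ for violet and 0.0213 min⁻¹ for teal. The rule meets its border early in the winter run, where the substrate falls almost in a straight line, by 0.150 min⁻¹ of the charge per minute and then 0.125 min⁻¹. Since the gas starts outside the solution, that fall is read as a ceiling on its crossing, 0.300 M min⁻¹.

The draw is then the rate multiplied by the charge and divided by this ceiling, with one as its zero, the even case where demand matches the ceiling; for grey it is 0.460. Spring stands at 0.235 and winter at 3.23, on opposite sides of one . Violet, at 3.25, lies beyond one, so its target is reckoned below grey's but above the winter plateau of 22%. Grey lies below one with less charge than spring, so it is reckoned at spring's 45% or higher. Teal, at 0.0652, is reckoned from its first-order rate to a conversion of 81.7%, and around that conversion the spring readings held between 32% and 39% of target, so this reckoning puts grey first.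

The forecast differs, naming teal with 33% in grey, 17% in violet and 42% in teal, on the grounds “I attribute the difference mainly to temperature”.

Grey holds most, 48.9%, against 33.8% in violet and 40.3% in teal, whose conversion at the end is 62.4%, less than the reckoned figure.

    crystals ⇌ by-product, rate k1*(cs1 - [by-product]) while solid is left; crystals form when [by-product] > cs1 (solubility = 0.280 M, k = 1.32 min⁻¹)
    gas ⇌ reagent, rate k2*(csat - [reagent]) (kL = 1.47 min⁻¹)
    substrate + reagent → target + by-product (k = 0.0505 L mol⁻¹ min⁻¹, Ea = 66.0 kJ mol⁻¹)
    substrate + target → side product (k = 0.0106 L mol⁻¹ min⁻¹, Ea = 69.0 kJ mol⁻¹)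
    (constants at 0 °C)

From the spring flask, moving the charge alone to grey's gives 52.2%, and moving the temperature alone gives 39.8%. At grey's charge, between the two flasks with 0% of their substrate left at the end, target falls as the draw rises: grey stands at 0.460 with 48.9%, and violet at 3.25 with 33.8%, while teal, with 38% left, stands outside this comparison. The same flask as grey run at 40 °C has a draw of 1.49 and lies between them , ending at 41.3%.

The readings stem from a simulated flask for substances that don't exist, and the scatter is random.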